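Retrosynthesis: the C7 ester and C19 acid are traced back to a C7–C19 bond (retro-Claisen). C4–C19 comes from an intramolecular nitronate Michael addition, C13–C16 from a ketyl–alkyne closure, C8–C15 from a Birch reduction–alkylation, and C1–C10 with C4–C5 from a Diels–Alder reaction.
Forward: 5-methoxy-1-indanone supplies ring B and an aromatic ring C, and ring A is added by cycloaddition. Ring C is then dearomatised, ring D is closed, and the temporary ring C4–C5–C6–C7–C19 is made and cut.
Stereochemistry: a chiral oxazaborolidinium catalyst sets C5 and C10 (cis, suprafacial). Ring A then covers the α face, so C15 (alkylation) and H9 (hydrogenation directed by the C16 hydroxyl and C20 ester) enter from the β face. C13 follows from the bridge, C4 from the tether, and C6 from a final equilibration.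
Enabling feature: on ring A the C4–C19 and C5–C6 bonds point to the same (α) face, and C7 has to end as a methyl ester. A C7 ketone on C6 can therefore carry C19 to C4 through a five-membered ring, and methanol/methoxide then splits that ring into the C7 ester and a C19 nitromethyl group.

Key step: step 19

Numbering: gibberellane numbering. Ring A = C1–C5, C10; ring B = C5, C6, C8, C9, C10; ring C = C8, C9, C11–C14; ring D = C8, C14, C13, C16, C15. C17 is the methylene, C18 the methyl, and C7, C19, C20 the carboxyl carbons.
Assumption: the configuration is taken exactly as the SMILES is written. H5, H9, C15, C20 and C7 lie on one face of ring B (called β) and C1, C4, C11 and C14 on the other (α), so rings A and C are both cis-fused to ring B on its α face.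

Step 1
Reactants: 1 5-methoxy-1-indanone
Product: 2 6-methoxy-1H-inden-3-yl triflate
Conditions: Tf2O, 2,6-di-tert-butyl-4-methylpyridine, CH2Cl2, 0→23 °C
Reagents that add atoms: triflic anhydride O=S(=O)(OS(=O)(=O)C(F)(F)F)C(F)(F)F
Why: Enol triflate formation, in which the ketone (future C10) can enolise only toward C5 and O-sulfonylation with a hindered pyridine base is routine for 1-indanones; no stereocentre is formed.

Step 2
Reactants: 2 6-methoxy-1H-inden-3-yl triflate
Product: 3 2-(trimethylsilyl)ethyl 6-methoxy-1H-indene-3-carboxylate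
Conditions: Pd(OAc)2, dppp, CO (1 atm), Et3N, Me3SiCH2CH2OH, DMF, 60 °C
Reagents that add atoms: carbon monoxide [C-]#[O+]; 2-(trimethylsilyl)ethanol C[Si](C)(C)CCO
Why: Palladium-catalysed alkoxycarbonylation of a vinyl triflate, in which oxidative addition to zerovalent palladium, CO insertion and capture by the alcohol install C20 as a fluoride-labile ester on the conjugated C5=C10 bond.

Step 3
Reactants: 3 2-(trimethylsilyl)ethyl 6-methoxy-1H-indene-3-carboxylate
Product: 4 2-(trimethylsilyl)ethyl 6-methoxy-1-oxo-1H-indene-3-carboxylate (indenone: C6 ketone, C5=C10, C20 ester on C10)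
Conditions: Rh2(cap)4 (dirhodium tetracaprolactamate, 1 mol %), 70 % aq. t-BuOOH, DCE, 40 °C; used at once
Reagents that add atoms: tert-butyl hydroperoxide CC(C)(C)OO
Why: Allylic/benzylic C–H oxidation, in which C6H2 is both benzylic and γ to the unsaturated ester and this radical oxidation is known to turn exactly that position into a 4-oxo-2-enoate.

Step 4
Reactants: 5 (E)-pent-3-en-2-one
Product: 6 (E)-2-(tert-butyldimethylsilyloxy)penta-1,3-diene
Conditions: TBSOTf, Et3N, Et2O, 0 °C
Reagents that add atoms: tert-butyldimethylsilyl triflate CC(C)(C)[Si](C)(C)OS(=O)(=O)C(F)(F)F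
Why: Soft enolisation and O-silylation at the methyl group of the enone gives the cross-conjugated 2-silyloxy diene with the E double bond unchanged.

Step 5
Reactants: 4 indenone ester; 6 silyloxy diene
Product: 7 cis-fused cycloadduct (rings A, B and aromatic C; C2 silyl enol ether; 4-methyl; C20 ester on C10; C6 ketone)
Conditions: (R)-oxazaborolidine from α,α-diphenylprolinol and o-tolylboroxine, activated with HNTf2 (20 mol %), CH2Cl2, −78 °C
Reagents that add atoms: none
Why: Catalytic enantioselective Diels–Alder reaction, in which the oxazaborolidinium ion binds the more basic C6 ketone and makes C10 the electrophilic end, so the nucleophilic CH2 terminus of 6 (C1) bonds to C10 and the methyl-bearing terminus (C4) to C5; suprafacial addition fixes H5 and C20 cis, the catalyst chooses the face (its mirror image is equally available if the sense proves opposite), and the endo-derived C4 centre is erased in step 17.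

Step 6
Reactants: 7 cycloadduct
Product: 8 C2 ethylene ketal of the hexahydrofluorenone
Conditions: HOCH2CH2OH, p-TsOH·H2O (cat.), benzene, reflux
Reagents that add atoms: ethylene glycol OCCO
Why: Acid-catalysed ketalisation, in which protonation of the silyl enol ether at C3 and capture by the diol mask C2 while the conjugated, hindered aryl ketone at C6 stays free and the cis A/B junction (the stable one) is kept.

Step 7
Reactants: 8 ketal aryl ketone; 9 tert-butyl(2-iodoethoxy)dimethylsilane
Product: 11 C8-(2-silyloxyethyl) 13-methoxy-9(11),13-diene C6 ketone, via lithium dienolate 10 (not isolated)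
Conditions: K (2.3 equiv), t-BuOH (1.0 equiv), NH3–THF, −78 °C; LiBr; then 9, −78→−33 °C
Reagents that add atoms: none
Why: Birch reduction–alkylation of an aryl ketone, in which two electrons and one proton (at C12, para to C8) convert the 3-methoxyaryl ketone into dienolate 10 before the isolated ester or ketal can react, and 10 is alkylated at C8 from the β face because C1 and C4 of the cis-fused ring A cover the α face, which sets the quaternary centre C8.

Step 8
Reactants: 11 diene ketone
Product: 12 16-hydroxy 9(11)-ene-6,13-dione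
Conditions: AcOH–THF–H2O (3:1:1), 23 °C
Reagents that add atoms: water O
Why: Mild acid hydrolysis cleaves the methyl enol ether (to the C13 ketone, with the C9=C11 bond left unconjugated) and the primary silyl ether, both of which react much faster than the dioxolane at C2.

Step 9
Reactants: 12 hydroxy enedione
Product: 13 9β-H saturated 16-hydroxy-6,13-dione
Conditions: [Ir(cod)(PCy3)(py)]PF6 (10 mol %), H2 (10 bar), CH2Cl2, 23 °C
Reagents that add atoms: none
Why: Hydroxyl- and ester-directed homogeneous hydrogenation, in which the cationic iridium complex is held by the C16 hydroxyl of the angular side chain and by the C20 ester carbonyl, both on the β face, and so delivers H2 to that face of the hindered C9=C11 bond against the steric bias, placing H9 cis to C15 and C20.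

Step 10
Reactants: 13 hydroxy dione
Product: 14 C16 aldehyde
Conditions: DMP, CH2Cl2, 0→23 °C; used crude
Reagents that add atoms: none
Why: Periodinane oxidation of a primary alcohol to the aldehyde under nearly neutral conditions that leave the ketal, the ester and the α-stereocentres untouched.

Step 11
Reactants: 14 keto aldehyde
Product: 15 C8-propargyl 6,13-dione
Conditions: dimethyl (1-diazo-2-oxopropyl)phosphonate, K2CO3, MeOH, 0→23 °C
Reagents that add atoms: dimethyl (1-diazo-2-oxopropyl)phosphonate CC(=O)C(=[N+]=[N-])P(=O)(OC)OC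
Why: Ohira–Bestmann (Seyferth–Gilbert) homologation adds C17 and is aldehyde-selective, and a transannular aldol between C12 and C16 can only be a reversible side equilibrium because its product cannot dehydrate at a bridgehead.

Step 12
Reactants: 15 alkynyl dione
Product: 16 tetracyclic 13-hydroxy-16-methylene C6 ketone
Conditions: SmI2 (2.5 equiv), HMPA, t-BuOH, THF, 0 °C
Reagents that add atoms: none
Why: Ketyl–alkyne reductive cyclisation, in which divalent samarium reduces the unhindered C13 ketone to its ketyl and this adds 5-exo-dig to C16 of the axial propargyl group, giving the bicyclo[3.2.1]octane, the bridgehead hydroxyl and the exocyclic methylene together; C13 can form only with the geometry imposed by the C8 tether, and the C6 ketone, flanked by C5 and quaternary C8 and lacking an acceptor, is left.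

Step 13
Reactants: 16 tertiary alcohol
Product: 17 13-O-TBS ether
Conditions: TBSOTf, 2,6-lutidine, CH2Cl2, 0 °C
Reagents that add atoms: tert-butyldimethylsilyl triflate CC(C)(C)[Si](C)(C)OS(=O)(=O)C(F)(F)F
Why: Silylation of a hindered tertiary alcohol with the silyl triflate and a weak, hindered base that does not enolise the C6 ketone.

Step 14
Reactants: 17 C6 ketone
Product: 18 C6 methoxymethylidene enol ether (E/Z mixture)
Conditions: MeOCH2PPh3Cl, KHMDS, THF, 0→50 °C
Reagents that add atoms: (methoxymethyl)triphenylphosphonium chloride COC[P+](c1ccccc1)(c1ccccc1)c1ccccc1.[Cl-]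
Why: Wittig methoxymethylenation adds C7 to the only free ketone, a reaction that works on cyclopentanones next to a quaternary carbon when the reactive ylide is used in excess.

Step 15
Reactants: 18 enol ether ketal
Product: 19 6α-formyl C2 ketone
Conditions: 1 M HCl, THF, 0→23 °C; used at once
Reagents that add atoms: water O
Why: Acid hydrolysis of the enol ether and the dioxolane, in which the rate-limiting protonation of C6 comes from the less crowded β face (H5 and C15 against C4 and C14), which puts the formyl group on the α face next to C4, and the hindered aldehyde is oxidised before it can equilibrate.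

Step 16
Reactants: 19 keto aldehyde
Product: 20 6α-carboxylic acid C2 ketone
Conditions: NaClO2, NaH2PO4, 2-methyl-2-butene, t-BuOH–H2O, 0→23 °C
Reagents that add atoms: sodium chlorite [Na+].[O-]Cl=O
Why: Pinnick oxidation converts the aldehyde to the acid in a weakly acidic buffer without epimerising C6, while the scavenger protects the C16 methylene from hypochlorite.

Step 17
Reactants: 20 keto acid
Product: 21 ring A 4-methyl-2-enone 6α-carboxylic acid
Conditions: IBX, DMSO, 70 °C
Reagents that add atoms: none
Why: IBX dehydrogenation of a ketone, in which only C3–C4 can be desaturated because C10 bears no hydrogen, so the enone forms as a single regioisomer and the C4 centre of the cycloadduct disappears.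

Step 18
Reactants: 21 enone acid; 22 nitromethane
Product: 24 ring A 4-methyl-2-enone with a 6α-nitroacetyl group, via acyl imidazolide 23 (not isolated)
Conditions: CDI, THF, 23 °C; then preformed MeNO2/KOt-Bu, THF, 0→23 °C; 1 M HCl
Reagents that add atoms: 1,1'-carbonyldiimidazole O=C(n1ccnc1)n1ccnc1 (its imidazolyl group stays only in 23)
Why: Acylation of nitromethane anion by an acyl imidazolide, the standard route to α-nitro ketones, in which the product is held as its nitronate until the quench, which protects C6 from epimerisation, and intermolecular attack on the β,β-disubstituted enone is slow.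

Step 19
Reactants: 24 nitroacetyl enone
Product: 26 C7–C19 bridged nitro cyclopentanone, via amidinium nitronate 25 (not isolated)
Conditions: DBU (1.2 equiv), MeCN, 23→45 °C; then AcOH
Reagents that add atoms: none
Why: DBU removes the very acidic C19 proton (between the C7 carbonyl and the nitro group) to give nitronate 25, whose carbon adds to C4, the β-carbon of the ring A enone, and the resulting C2 enolate is protonated at C3. The closest known reaction type is the intramolecular Michael addition of α-nitro ketones, and of nitronates in general, to enones. The one new ring (C4, C5, C6, C7, C19) closes 5-exo-trig and is cis-fused to ring A at C4–C5 and to ring B at C5–C6, so with the cis A/B junction an all-cis bowl around C5 results and no trans junction is built. The new quaternary centre C4 is controlled by the tether: C6 leaves C5 on the α face of ring A, the chain C6–C7–C19 can reach C4 only from that face, and C18 is pushed to the β face beside H5 and C20, while C19 stays acidic and its configuration does not matter. The step needs facial selectivity at C4 (given by the tether), the α configuration at C6 (installed in step 15 and frozen here because the nitronate makes H6 far less acidic) and chemoselectivity for C19 over the α′ and γ positions of the enone (given by the large acidity gap, so a mild amidine base suffices). The equilibrium is helped by intramolecularity and by storage of the product as an equally stabilised nitronate until the acidic quench.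

Step 20
Reactants: 26 bridged nitro cyclopentanone
Product: 27 6α-methyl ester with C19 nitromethyl group and C2 ketone
Conditions: NaOMe (0.1 equiv), MeOH, 0→23 °C
Reagents that add atoms: methanol CO
Why: Retro-Claisen cleavage of a cyclic α-nitro ketone, in which methoxide adds to the nitro-activated C7 carbonyl and expels the C19 nitronate to give the C7 methyl ester and the nitromethyl group on C4; only catalytic base is used because a full equivalent would hold the ring closed as its nitronate and could start retro-Michael loss of C19.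

Step 21
Reactants: 27 nitro keto ester
Product: 28 C2 tosylhydrazone
Conditions: TsNHNH2, AcOH (cat.), EtOH, 50 °C
Reagents that add atoms: p-toluenesulfonyl hydrazide Cc1ccc(cc1)S(=O)(=O)NN
Why: Hydrazone condensation at the only ketone, under weakly acidic conditions that leave the nitro group, both esters and the silyl ether untouched.

Step 22
Reactants: 28 tosylhydrazone
Product: 29 2-deoxo nitro ester
Conditions: catecholborane, CHCl3, −10 °C; then NaOAc·3H2O, reflux
Reagents that add atoms: none
Why: Caglioti-type tosylhydrazone reduction, in which hydride addition to C=N, loss of sulfinate and extrusion of N2 from the diazene give C2H2, while uncatalysed catecholborane is too slow at this temperature to touch the C16 methylene.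

Step 23
Reactants: 29 nitro ester
Product: 30 C19 carboxylic acid (still 6α ester)
Conditions: NaNO2, AcOH, DMSO, 35 °C
Reagents that add atoms: sodium nitrite [Na+].[O-]N=O
Why: Nitrite-mediated oxidation of a primary nitroalkane to the acid (a Nef-type conversion through the nitrolic acid and nitrile oxide), placed after removal of the C2 ketone because that ketone would be nitrosated at its α positions.

Step 24
Reactants: 30 6α ester
Product: 31 6β ester (C6 equilibrated)
Conditions: NaOMe (5 equiv), MeOH, 60 °C; then 1 M HCl
Reagents that add atoms: none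
Why: Base equilibration of an ester α-centre, in which C19 is now a carboxylate that cannot re-close onto C7, so C6 should settle with its ester on the β face away from C4, C14 and the C19 group, while the C20 ester on quaternary C10 is too hindered for methoxide.

Step 25
Reactants: 31 protected diacid monoester
Product: 32 target (C19 and C20 acids, C7 methyl ester, 13-hydroxyl)
Conditions: TBAF, THF, 23→50 °C; then 1 M HCl
Reagents that add atoms: none
Why: Fluoride deprotection fragments the 2-(trimethylsilyl)ethyl ester and cleaves the tertiary silyl ether in one operation without acid, which avoids rearrangement of the 13-hydroxy-16-ene unit.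

Compound list
1 | 5-methoxy-1-indanone | COc1ccc2c(c1)CCC2=O | starting material
2 | 6-methoxy-1H-inden-3-yl triflate | COc1ccc2c(c1)CC=C2OS(=O)(=O)C(F)(F)F | intermediate
3 | 2-(trimethylsilyl)ethyl 6-methoxy-1H-indene-3-carboxylate | COc1ccc2c(c1)CC=C2C(=O)OCC[Si](C)(C)C | intermediate
4 | 2-(trimethylsilyl)ethyl 6-methoxy-1-oxo-1H-indene-3-carboxylate | COc1ccc2c(c1)C(=O)C=C2C(=O)OCC[Si](C)(C)C | intermediate
5 | (E)-pent-3-en-2-one | C/C=C/C(C)=O | starting material
6 | (E)-2-(tert-butyldimethylsilyloxy)penta-1,3-diene | C=C(O[Si](C)(C)C(C)(C)C)/C=C/C | intermediate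
7 | cis-fused Diels–Alder adduct, C2 silyl enol ether | COc1cc2c(cc1)[C@@]1(C(=O)OCC[Si](C)(C)C)CC(O[Si](C)(C)C(C)(C)C)=C[C@@H](C)[C@H]1C2=O | intermediate
8 | C2 ethylene ketal, C6 aryl ketone | COc1cc2c(cc1)[C@@]1(C(=O)OCC[Si](C)(C)C)CC3(OCCO3)C[C@@H](C)[C@H]1C2=O | intermediate
9 | tert-butyl(2-iodoethoxy)dimethylsilane | CC(C)(C)[Si](C)(C)OCCI | starting material
10 | lithium dienolate (C6–O, C6=C8, C9=C11, C13=C14) | [Li+].COC1=CC2=C([O-])[C@@H]3[C@H](C)CC4(OCCO4)C[C@]3(C(=O)OCC[Si](C)(C)C)C2=CC1 | intermediate
11 | C8-(2-silyloxyethyl) 13-methoxy-9(11),13-diene C6 ketone | CC(C)(C)[Si](C)(C)OCC[C@]23C=C(OC)CC=C2[C@@]1(C(=O)OCC[Si](C)(C)C)CC4(OCCO4)C[C@@H](C)[C@H]1C3=O | intermediate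
12 | 16-hydroxy 9(11)-ene-6,13-dione | OCC[C@]23CC(=O)CC=C2[C@@]1(C(=O)OCC[Si](C)(C)C)CC4(OCCO4)C[C@@H](C)[C@H]1C3=O | intermediate
13 | 9β-H 16-hydroxy-6,13-dione | OCC[C@]23CC(=O)CC[C@H]2[C@@]1(C(=O)OCC[Si](C)(C)C)CC4(OCCO4)C[C@@H](C)[C@H]1C3=O | intermediate
14 | C16 aldehyde 6,13-dione | O=CC[C@]23CC(=O)CC[C@H]2[C@@]1(C(=O)OCC[Si](C)(C)C)CC4(OCCO4)C[C@@H](C)[C@H]1C3=O | intermediate
15 | C8-propargyl 6,13-dione | C#CC[C@]23CC(=O)CC[C@H]2[C@@]1(C(=O)OCC[Si](C)(C)C)CC4(OCCO4)C[C@@H](C)[C@H]1C3=O | intermediate
16 | tetracyclic 13-hydroxy-16-methylene C6 ketone | C=C1C[C@]23C[C@@]1(O)CC[C@H]2[C@@]1(C(=O)OCC[Si](C)(C)C)CC4(OCCO4)C[C@@H](C)[C@H]1C3=O | intermediate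
17 | 13-O-TBS ether | C=C1C[C@]23C[C@@]1(O[Si](C)(C)C(C)(C)C)CC[C@H]2[C@@]1(C(=O)OCC[Si](C)(C)C)CC4(OCCO4)C[C@@H](C)[C@H]1C3=O | intermediate
18 | C6 methoxymethylidene enol ether (E/Z) | C=C1C[C@]23C[C@@]1(O[Si](C)(C)C(C)(C)C)CC[C@H]2[C@@]1(C(=O)OCC[Si](C)(C)C)CC4(OCCO4)C[C@@H](C)[C@H]1C3=COC | intermediate
19 | 6α-formyl C2 ketone | C=C1C[C@]23C[C@@]1(O[Si](C)(C)C(C)(C)C)CC[C@H]2[C@@]1(C(=O)OCC[Si](C)(C)C)CC(=O)C[C@@H](C)[C@H]1[C@H]3C=O | intermediate
20 | 6α-carboxylic acid C2 ketone | C=C1C[C@]23C[C@@]1(O[Si](C)(C)C(C)(C)C)CC[C@H]2[C@@]1(C(=O)OCC[Si](C)(C)C)CC(=O)C[C@@H](C)[C@H]1[C@H]3C(=O)O | intermediate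
21 | 4-methyl-2-enone 6α-carboxylic acid | C=C1C[C@]23C[C@@]1(O[Si](C)(C)C(C)(C)C)CC[C@H]2[C@@]1(C(=O)OCC[Si](C)(C)C)CC(=O)C=C(C)[C@H]1[C@H]3C(=O)O | intermediate
22 | nitromethane | C[N+](=O)[O-] | starting material
23 | acyl imidazolide of 21 | C=C1C[C@]23C[C@@]1(O[Si](C)(C)C(C)(C)C)CC[C@H]2[C@@]1(C(=O)OCC[Si](C)(C)C)CC(=O)C=C(C)[C@H]1[C@H]3C(=O)n4ccnc4 | intermediate
24 | 4-methyl-2-enone with 6α-nitroacetyl group (key-step precursor) | C=C1C[C@]23C[C@@]1(O[Si](C)(C)C(C)(C)C)CC[C@H]2[C@@]1(C(=O)OCC[Si](C)(C)C)CC(=O)C=C(C)[C@H]1[C@H]3C(=O)C[N+](=O)[O-] | intermediate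
25 | DBU-H nitronate of 24 | C=C1C[C@]23C[C@@]1(O[Si](C)(C)C(C)(C)C)CC[C@H]2[C@@]1(C(=O)OCC[Si](C)(C)C)CC(=O)C=C(C)[C@H]1[C@H]3C(=O)C=[N+]([O-])[O-].C1CCC2=[NH+]CCCN2CC1 | intermediate
26 | C7–C19 bridged nitro cyclopentanone (C19 labile, drawn arbitrarily) | C=C1C[C@]23C[C@@]1(O[Si](C)(C)C(C)(C)C)CC[C@H]2[C@@]1(C(=O)OCC[Si](C)(C)C)CC(=O)C[C@]4(C)[C@H]1[C@H]3C(=O)[C@@H]4[N+](=O)[O-] | intermediate
27 | 6α-methyl ester, C19 nitromethyl, C2 ketone | C=C1C[C@]23C[C@@]1(O[Si](C)(C)C(C)(C)C)CC[C@H]2[C@@]1(C(=O)OCC[Si](C)(C)C)CC(=O)C[C@@](C)(C[N+](=O)[O-])[C@H]1[C@H]3C(=O)OC | intermediate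
28 | C2 tosylhydrazone of 27 | C=C1C[C@]23C[C@@]1(O[Si](C)(C)C(C)(C)C)CC[C@H]2[C@@]1(C(=O)OCC[Si](C)(C)C)CC(=NNS(=O)(=O)c4ccc(C)cc4)C[C@@](C)(C[N+](=O)[O-])[C@H]1[C@H]3C(=O)OC | intermediate
29 | 2-deoxo nitro ester (6α) | C=C1C[C@]23C[C@@]1(O[Si](C)(C)C(C)(C)C)CC[C@H]2[C@@]1(C(=O)OCC[Si](C)(C)C)CCC[C@@](C)(C[N+](=O)[O-])[C@H]1[C@H]3C(=O)OC | intermediate
30 | C19 acid, 6α ester | C=C1C[C@]23C[C@@]1(O[Si](C)(C)C(C)(C)C)CC[C@H]2[C@@]1(C(=O)OCC[Si](C)(C)C)CCC[C@@](C)(C(=O)O)[C@H]1[C@H]3C(=O)OC | intermediate
31 | C19 acid, 6β ester | C=C1C[C@]23C[C@@]1(O[Si](C)(C)C(C)(C)C)CC[C@H]2[C@@]1(C(=O)OCC[Si](C)(C)C)CCC[C@@](C)(C(=O)O)[C@H]1[C@@H]3C(=O)OC | intermediate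
32 | CNP0285449.1 | C=C1C[C@]23C[C@@]1(O)CC[C@H]2[C@@]1(C(=O)O)CCC[C@@](C)(C(=O)O)[C@H]1[C@@H]3C(=O)OC | target

Total steps: 25. Longest linear sequence: 24 (steps 1–3 and 5–25, from 1 to 32).

Steps most likely to fail

Step 19. The closure may stall, because addition of a doubly stabilised nitronate to a β,β-disubstituted enone carbon is reversible and builds a quaternary centre. The α configuration at C6 may also be lost before closure. The fallback lowers the oxidation level of the tether; it sets out from 23 and comes back at 26. Reduction of 23 with LiAlH(Ot-Bu)3 at −78 °C gives the 6-formyl enone F1. Nitromethane and DBU add to the aldehyde (Henry reaction) to give the β-nitro alcohol F2. Its far more nucleophilic nitronate closes the same C4–C19 bond in the same flask to the bridged nitro cyclopentanol F3. Reversible Henry addition and aldehyde enolisation keep supplying the α-epimer at C6. DMP oxidation of F3 gives 26.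

Step 9. Hydrogen may be delivered to the α face, or the C9=C11 bond between two quaternary carbons may not react, because the flexible primary hydroxyl and the ester are only moderate directing groups. The fallback installs a closer director; it sets out from 12 and comes back at 14. L-Selectride attacks the C13 ketone from the α face, away from the axial C15 chain, and gives the 13β-axial homoallylic diol F4. Hydrogenation with [Ir(cod)(PCy3)(py)]PF6, now anchored by the ring hydroxyl on the β face, gives the saturated diol F5. Excess DMP oxidises both carbinols at once to 14.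

Step 5. A fast uncatalysed background cycloaddition of this very reactive indenone may erode facial discrimination by the catalyst. The fallback replaces catalysis by resolution; it sets out from 4 and 6 and comes back at 8. The cycloaddition is run with Et2AlCl and gives 7 together with its mirror image ent-7 F6. Ketalisation with (R,R)-hydrobenzoin and TsOH gives the hydrobenzoin ketal of the wanted series F7 and the diastereomeric ketal of the mirror-image series F8, which are separated by crystallisation or chromatography. Exchange of F7 with ethylene glycol and TsOH gives 8.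

Further compounds
F1 | step 19 | 6α-formyl 4-methyl-2-enone | C=C1C[C@]23C[C@@]1(O[Si](C)(C)C(C)(C)C)CC[C@H]2[C@@]1(C(=O)OCC[Si](C)(C)C)CC(=O)C=C(C)[C@H]1[C@H]3C=O
F2 | step 19 | β-nitro alcohol (C7 carbinol, epimers at C7) | C=C1C[C@]23C[C@@]1(O[Si](C)(C)C(C)(C)C)CC[C@H]2[C@@]1(C(=O)OCC[Si](C)(C)C)CC(=O)C=C(C)[C@H]1[C@H]3C(O)C[N+](=O)[O-]
F3 | step 19 | bridged nitro cyclopentanol (C7 and C19 undefined) | C=C1C[C@]23C[C@@]1(O[Si](C)(C)C(C)(C)C)CC[C@H]2[C@@]1(C(=O)OCC[Si](C)(C)C)CC(=O)C[C@]4(C)[C@H]1[C@H]3C(O)C4[N+](=O)[O-]
F4 | step 9 | 13β,16-diol 9(11)-ene C6 ketone | OCC[C@]23C[C@H](O)CC=C2[C@@]1(C(=O)OCC[Si](C)(C)C)CC4(OCCO4)C[C@@H](C)[C@H]1C3=O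
F5 | step 9 | 9β-H 13β,16-diol C6 ketone | OCC[C@]23C[C@H](O)CC[C@H]2[C@@]1(C(=O)OCC[Si](C)(C)C)CC4(OCCO4)C[C@@H](C)[C@H]1C3=O
F6 | step 5 | ent-7 | COc1cc2c(cc1)[C@]1(C(=O)OCC[Si](C)(C)C)CC(O[Si](C)(C)C(C)(C)C)=C[C@H](C)[C@@H]1C2=O
F7 | step 5 | (R,R)-hydrobenzoin ketal, wanted series | COc1cc2c(cc1)[C@@]1(C(=O)OCC[Si](C)(C)C)CC3(O[C@H](c4ccccc4)[C@@H](c4ccccc4)O3)C[C@@H](C)[C@H]1C2=O
F8 | step 5 | (R,R)-hydrobenzoin ketal, mirror-image series | COc1cc2c(cc1)[C@]1(C(=O)OCC[Si](C)(C)C)CC3(O[C@H](c4ccccc4)[C@@H](c4ccccc4)O3)C[C@H](C)[C@@H]1C2=O
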